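The route rests on cutting the cyclohexenone (C1 ketone, C2/C3 methoxy, C4 carbinol, C5 side chain, C6 methyl) at C4–C5 and C6–C1: C1–C4 with both methoxy groups are the four-membered ring of dimethyl squarate. In the key step propenyllithium adds to a squarate monoketal of threo-hydrobenzoin; oxy-anion-driven 4π opening and 6π closure expand the cyclobutene by C5 and C6 to the six-membered ring, the temporary dioxolane ring sets C6, and the enolate formed is alkylated at C5 by the complete side-chain bromide, made from farnesol. Reduction (C4) and ketal hydrolysis (C1 ketone) follow.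

Key step: step 12

Remark: ring atoms are numbered as in the target (C1 ketone to C6 methyl-bearing carbon) and side-chain atoms are primed from C1′ on C5; the sense of induction by the ketal in step 12 is not assigned in advance, and both enantiomers of the diol are equally available.

Step 1
Reactants: 1 (2E,6E)-farnesol
Product: 2 (2E,6E)-farnesyl 4-methoxybenzyl ether
Conditions: NaH, 4-methoxybenzyl chloride, Bu4NI (cat.), THF/DMF, 0 °C to rt
Reagents that add atoms: 4-methoxybenzyl chloride (COc1ccc(CCl)cc1)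
Why: Williamson etherification of the primary allylic alkoxide; the PMB ether survives the hydride and silylation steps and is later removed oxidatively beside silyl ethers.

Step 2
Reactants: 2 (2E,6E)-farnesyl 4-methoxybenzyl ether
Product: 4 racemic 10,11-epoxide of 2, via bromohydrin 3 (not isolated)
Conditions: NBS, THF/H2O, 0 °C; then K2CO3, MeOH, rt
Reagents that add atoms: water (O)
Why: Bromohydrin formation in aqueous medium should favour the terminal trisubstituted alkene (the 2,3-alkene is deactivated by the allylic ether), and intramolecular Williamson closure gives the epoxide; its stereocenter is removed in step 3.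

Step 3
Reactants: 4 racemic 10,11-epoxide of 2
Product: 6 (4E,8E)-10-[(4-methoxybenzyl)oxy]-4,8-dimethyldeca-4,8-dienal, via 10,11-diol 5 (not isolated)
Conditions: H5IO6, THF/H2O, 0 °C
Reagents that add atoms: none
Why: Acid opening of the epoxide to the glycol and Malaprade cleavage remove the terminal isopropylidene carbons as acetone and leave the C10′ aldehyde.

Step 4
Reactants: 6 (4E,8E)-10-[(4-methoxybenzyl)oxy]-4,8-dimethyldeca-4,8-dienal; 7 ethyl 2-(triphenyl-λ5-phosphanylidene)propanoate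
Product: 9 ethyl (2E,4S,6E,10E)-4-(anilinooxy)-12-[(4-methoxybenzyl)oxy]-2,6,10-trimethyldodeca-2,6,10-trienoate, via (S)-α-anilinooxy aldehyde 8 (not isolated)
Conditions: PhNO (1.0 equiv), D-proline (20 mol%), DMSO, rt; then 7, CH2Cl2, 0 °C to rt
Reagents that add atoms: nitrosobenzene (O=Nc1ccccc1)
Why: Proline-catalysed enamine α-aminoxylation sets C9′ (D-proline should give the S centre), and the labile aldehyde is trapped in the same flask by Wittig olefination with the stabilised ylide, which should give the (E)-trisubstituted enoate.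

Step 5
Reactants: 9 ethyl (2E,4S,6E,10E)-4-(anilinooxy)-12-[(4-methoxybenzyl)oxy]-2,6,10-trimethyldodeca-2,6,10-trienoate
Product: 10 ethyl (2E,4S,6E,10E)-4-hydroxy-12-[(4-methoxybenzyl)oxy]-2,6,10-trimethyldodeca-2,6,10-trienoate
Conditions: Zn, AcOH/THF, rt
Reagents that add atoms: none
Why: Reductive cleavage of the weak N–O bond frees the C9′ hydroxyl without touching the enoate, the PMB ether or the alkenes.

Step 6
Reactants: 10 ethyl (2E,4S,6E,10E)-4-hydroxy-12-[(4-methoxybenzyl)oxy]-2,6,10-trimethyldodeca-2,6,10-trienoate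
Product: 11 (2E,4S,6E,10E)-12-[(4-methoxybenzyl)oxy]-2,6,10-trimethyldodeca-2,6,10-triene-1,4-diol
Conditions: DIBAL-H (3.5 equiv), CH2Cl2, −78 °C; Rochelle salt work-up
Reagents that add atoms: none
Why: 1,2-Reduction of the enoate gives the primary allylic alcohol (C12′) with the E geometry unchanged.

Step 7
Reactants: 11 (2E,4S,6E,10E)-12-[(4-methoxybenzyl)oxy]-2,6,10-trimethyldodeca-2,6,10-triene-1,4-diol
Product: 12 bis(tert-butyldimethylsilyl) ether of 11
Conditions: TBSCl, imidazole, DMF, rt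
Reagents that add atoms: tert-butyldimethylsilyl chloride (CC(C)(C)[Si](C)(C)Cl)
Why: Standard silylation of the primary and the secondary allylic alcohol.

Step 8
Reactants: 12 bis(tert-butyldimethylsilyl) ether of 11
Product: 13 (2E,6E,9S,10E)-9,12-bis[(tert-butyldimethylsilyl)oxy]-3,7,11-trimethyldodeca-2,6,10-trien-1-ol
Conditions: DDQ, CH2Cl2/pH 7 buffer, 0 °C
Reagents that add atoms: none
Why: Oxidative PMB cleavage by benzylic hydride abstraction leaves the TBS ethers and the trisubstituted alkenes intact.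

Step 9
Reactants: 13 (2E,6E,9S,10E)-9,12-bis[(tert-butyldimethylsilyl)oxy]-3,7,11-trimethyldodeca-2,6,10-trien-1-ol
Product: 15 (2E,6E,9S,10E)-1-bromo-9,12-bis[(tert-butyldimethylsilyl)oxy]-3,7,11-trimethyldodeca-2,6,10-triene, via allylic mesylate 14 (not isolated)
Conditions: MsCl, Et3N, THF, −40 °C; then LiBr, THF, 0 °C
Reagents that add atoms: lithium bromide ([Li+].[Br-])
Why: Mesylation and SN2 displacement at the primary allylic carbon should give the (E)-allylic bromide without allylic transposition.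

Step 10
Reactants: 16 threo-1,2-diphenylethane-1,2-diol (hydrobenzoin; enantiomer chosen for the R centre at C6 in step 12)
Product: 17 threo-1,2-diphenyl-1,2-bis(trimethylsilyloxy)ethane
Conditions: Me3SiCl, Et3N, CH2Cl2, 0 °C to rt
Reagents that add atoms: chlorotrimethylsilane (C[Si](C)(C)Cl)
Why: Silylation of both hydroxyl groups provides the bis-silyl ether needed for aprotic ketalisation.

Step 11
Reactants: 18 dimethyl squarate; 17 threo-1,2-diphenyl-1,2-bis(trimethylsilyloxy)ethane
Product: 19 2,3-dimethoxy-trans-6,7-diphenyl-5,8-dioxaspiro[3.4]oct-2-en-1-one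
Conditions: TMSOTf (cat.), CH2Cl2, −78 to −20 °C; pyridine quench
Reagents that add atoms: none
Why: Noyori ketalisation of one of the two equivalent carbonyl groups, driven by formation of hexamethyldisiloxane; the remaining carbonyl is then a less electrophilic vinylogous ester, and the C2-symmetric diol creates no new stereocenter.

Step 12
Reactants: 19 2,3-dimethoxy-trans-6,7-diphenyl-5,8-dioxaspiro[3.4]oct-2-en-1-one; 20 (E)-1-bromoprop-1-ene; 15 (2E,6E,9S,10E)-1-bromo-9,12-bis[(tert-butyldimethylsilyl)oxy]-3,7,11-trimethyldodeca-2,6,10-triene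
Product: 25 (9R,10R)-9-[(2E,6E,9S,10E)-9,12-bis[(tert-butyldimethylsilyl)oxy]-3,7,11-trimethyldodeca-2,6,10-trienyl]-6,7-dimethoxy-10-methyl-trans-2,3-diphenyl-1,4-dioxaspiro[4.5]dec-6-en-8-one, via (E)-prop-1-enyllithium 21 (not isolated), via lithium cyclobutenolate 22 (not isolated), via lithium trienolate 23 (not isolated), via lithium dienolate 24 (not isolated)
Conditions: 20, t-BuLi (2.0 equiv), Et2O, −78 °C; 19, THF, −78 °C to rt; then DMPU, 15, −78 to 0 °C; aq. NH4Cl
Reagents that add atoms: none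
Why: Propenyllithium adds 1,2 to the single carbonyl of 19; in the cyclobutenolate the O⁻ substituent rotates outward in the conrotatory 4π opening of the C1–C4 bond, which turns the propenyl group inward (cis to C2 across the new C3=C4 bond) as the next step needs. The trienolate then closes the six-membered carbocycle by a thermal disrotatory 6π electrocyclisation (new bond C1–C6) and gives the lithium enolate of the ring-expanded ketone, which is C-alkylated at C5 by 15. The closest known reaction type is the oxy-anion-accelerated 4π/6π two-carbon ring expansion of cyclobutenones (and of ketals of benzocyclobutenediones) on addition of alkenyllithiums, followed by ordinary enolate allylation. C6 is set in the electrocyclisation by the C2-symmetric trans-diphenyldioxolane: the outward methyl group of the (E)-propenyl terminus should end on the ring face away from the phenyl group that flanks the forming C1–C6 bond, which with the appropriate diol enantiomer is the R centre of the target. C5 is set by substrate control, the bromide entering anti to the adjacent C6 methyl group (5,6-trans). The step needs 1,2- rather than conjugate addition (hard lithium reagent at −78 °C), outward rotation of O⁻ (its strong donor preference), and mono-C-alkylation by SN2 (primary allylic bromide, DMPU, low temperature); a minor isomer from the 6π step is a diastereomer of 25 and separable.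

Step 13
Reactants: 25 ketal-protected 5,6-trans enone
Product: 26 (8R,9R,10R)-9-[(2E,6E,9S,10E)-9,12-bis[(tert-butyldimethylsilyl)oxy]-3,7,11-trimethyldodeca-2,6,10-trienyl]-6,7-dimethoxy-10-methyl-trans-2,3-diphenyl-1,4-dioxaspiro[4.5]dec-6-en-8-ol
Conditions: L-Selectride, THF, −78 °C
Reagents that add atoms: none
Why: The bulky hydride should reduce the β,β-disubstituted enone 1,2 from the face opposite to the adjacent C5 substituent, as with 2-alkylcyclohexanones, and so give the 4,5-cis alcohol.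

Step 14
Reactants: 26 ketal-protected 4,5-cis allylic alcohol
Product: 27 (4R,5R,6R)-5-[(2E,6E,9S,10E)-9,12-bis[(tert-butyldimethylsilyl)oxy]-3,7,11-trimethyldodeca-2,6,10-trienyl]-4-hydroxy-2,3-dimethoxy-6-methylcyclohex-2-en-1-one
Conditions: 1 M aq. HCl/THF (1:5), 0 °C
Reagents that add atoms: water (O)
Why: The ketal ionises easily because its oxocarbenium ion is conjugated with the dimethoxy alkene, so mild acid hydrolysis should release the C1 vinylogous-ester ketone and the auxiliary diol while C6 stays in the favoured trans arrangement.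

Step 15
Reactants: 27 bis-TBS ether of the target
Product: 28 (4R,5R,6R)-4-hydroxy-5-[(2E,6E,9S,10E)-9,12-dihydroxy-3,7,11-trimethyldodeca-2,6,10-trienyl]-2,3-dimethoxy-6-methylcyclohex-2-en-1-one (target)
Conditions: HF·pyridine, pyridine, THF, 0 °C to rt
Reagents that add atoms: none
Why: Buffered fluoride cleavage of both silyl ethers avoids base-induced dehydration of the 4-hydroxy enone and should give the target.

Compound list
1 | (2E,6E)-farnesol | OC/C=C(\C)CC/C=C(\C)CCC=C(C)C | starting material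
2 | (2E,6E)-farnesyl 4-methoxybenzyl ether | COc1ccc(COC/C=C(\C)CC/C=C(\C)CCC=C(C)C)cc1 | intermediate
3 | 10-bromo-11-hydroxy-10,11-dihydro derivative of 2 (bromohydrin, racemic) | COc1ccc(COC/C=C(\C)CC/C=C(\C)CCC(Br)C(C)(C)O)cc1 | intermediate
4 | 10,11-epoxide of 2 (racemic) | COc1ccc(COC/C=C(\C)CC/C=C(\C)CCC2OC2(C)C)cc1 | intermediate
5 | 10,11-diol of 2 (racemic) | COc1ccc(COC/C=C(\C)CC/C=C(\C)CCC(O)C(C)(C)O)cc1 | intermediate
6 | (4E,8E)-10-[(4-methoxybenzyl)oxy]-4,8-dimethyldeca-4,8-dienal | COc1ccc(COC/C=C(\C)CC/C=C(\C)CCC=O)cc1 | intermediate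
7 | ethyl 2-(triphenyl-λ5-phosphanylidene)propanoate | CCOC(=O)C(C)=P(c1ccccc1)(c1ccccc1)c1ccccc1 | starting material
8 | (2S,4E,8E)-2-(anilinooxy)-10-[(4-methoxybenzyl)oxy]-4,8-dimethyldeca-4,8-dienal | COc1ccc(COC/C=C(\C)CC/C=C(\C)C[C@H](ONc2ccccc2)C=O)cc1 | intermediate
9 | ethyl (2E,4S,6E,10E)-4-(anilinooxy)-12-[(4-methoxybenzyl)oxy]-2,6,10-trimethyldodeca-2,6,10-trienoate | COc1ccc(COC/C=C(\C)CC/C=C(\C)C[C@H](ONc2ccccc2)/C=C(\C)C(=O)OCC)cc1 | intermediate
10 | ethyl (2E,4S,6E,10E)-4-hydroxy-12-[(4-methoxybenzyl)oxy]-2,6,10-trimethyldodeca-2,6,10-trienoate | COc1ccc(COC/C=C(\C)CC/C=C(\C)C[C@H](O)/C=C(\C)C(=O)OCC)cc1 | intermediate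
11 | (2E,4S,6E,10E)-12-[(4-methoxybenzyl)oxy]-2,6,10-trimethyldodeca-2,6,10-triene-1,4-diol | COc1ccc(COC/C=C(\C)CC/C=C(\C)C[C@H](O)/C=C(\C)CO)cc1 | intermediate
12 | (2E,6E,9S,10E)-9,12-bis[(tert-butyldimethylsilyl)oxy]-1-[(4-methoxybenzyl)oxy]-3,7,11-trimethyldodeca-2,6,10-triene | COc1ccc(COC/C=C(\C)CC/C=C(\C)C[C@H](O[Si](C)(C)C(C)(C)C)/C=C(\C)CO[Si](C)(C)C(C)(C)C)cc1 | intermediate
13 | (2E,6E,9S,10E)-9,12-bis[(tert-butyldimethylsilyl)oxy]-3,7,11-trimethyldodeca-2,6,10-trien-1-ol | OC/C=C(\C)CC/C=C(\C)C[C@H](O[Si](C)(C)C(C)(C)C)/C=C(\C)CO[Si](C)(C)C(C)(C)C | intermediate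
14 | methanesulfonate of 13 | CS(=O)(=O)OC/C=C(\C)CC/C=C(\C)C[C@H](O[Si](C)(C)C(C)(C)C)/C=C(\C)CO[Si](C)(C)C(C)(C)C | intermediate
15 | (2E,6E,9S,10E)-1-bromo-9,12-bis[(tert-butyldimethylsilyl)oxy]-3,7,11-trimethyldodeca-2,6,10-triene | BrC/C=C(\C)CC/C=C(\C)C[C@H](O[Si](C)(C)C(C)(C)C)/C=C(\C)CO[Si](C)(C)C(C)(C)C | intermediate
16 | threo-1,2-diphenylethane-1,2-diol (hydrobenzoin, one enantiomer; hand of the diol not drawn here or in its derivatives) | OC(c1ccccc1)C(O)c1ccccc1 | starting material
17 | threo-1,2-diphenyl-1,2-bis(trimethylsilyloxy)ethane | C[Si](C)(C)OC(c1ccccc1)C(O[Si](C)(C)C)c1ccccc1 | intermediate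
18 | dimethyl squarate (3,4-dimethoxycyclobut-3-ene-1,2-dione) | COC1=C(OC)C(=O)C1=O | starting material
19 | 2,3-dimethoxy-trans-6,7-diphenyl-5,8-dioxaspiro[3.4]oct-2-en-1-one | COC1=C(OC)C2(OC(c3ccccc3)C(c3ccccc3)O2)C1=O | intermediate
20 | (E)-1-bromoprop-1-ene | C/C=C/Br | starting material
21 | (E)-prop-1-enyllithium | C/C=C/[Li] | intermediate
22 | lithium 2,3-dimethoxy-trans-6,7-diphenyl-1-[(E)-prop-1-enyl]-5,8-dioxaspiro[3.4]oct-2-en-1-olate (either configuration at C1) | COC1=C(OC)C2(OC(c3ccccc3)C(c3ccccc3)O2)C1(O[Li])/C=C/C | intermediate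
23 | lithium trienolate from ring opening of 22 (propenyl cis to the ketene-acetal arm; trans-4,5-diphenyl-1,3-dioxolan-2-ylidene terminus) | C/C=C/C(O[Li])=C(OC)\C(OC)=C1OC(c2ccccc2)C(c2ccccc2)O1 | intermediate
24 | lithium (10R)-6,7-dimethoxy-10-methyl-trans-2,3-diphenyl-1,4-dioxaspiro[4.5]deca-6,8-dien-8-olate | COC1=C(OC)C(O[Li])=C[C@@H](C)C12OC(c3ccccc3)C(c3ccccc3)O2 | intermediate
25 | (9R,10R)-9-[(2E,6E,9S,10E)-9,12-bis[(tert-butyldimethylsilyl)oxy]-3,7,11-trimethyldodeca-2,6,10-trienyl]-6,7-dimethoxy-10-methyl-trans-2,3-diphenyl-1,4-dioxaspiro[4.5]dec-6-en-8-one | COC1=C(OC)C(=O)[C@H](C/C=C(\C)CC/C=C(\C)C[C@H](O[Si](C)(C)C(C)(C)C)/C=C(\C)CO[Si](C)(C)C(C)(C)C)[C@@H](C)C12OC(c3ccccc3)C(c3ccccc3)O2 | intermediate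
26 | (8R,9R,10R)-9-[(2E,6E,9S,10E)-9,12-bis[(tert-butyldimethylsilyl)oxy]-3,7,11-trimethyldodeca-2,6,10-trienyl]-6,7-dimethoxy-10-methyl-trans-2,3-diphenyl-1,4-dioxaspiro[4.5]dec-6-en-8-ol | COC1=C(OC)[C@H](O)[C@H](C/C=C(\C)CC/C=C(\C)C[C@H](O[Si](C)(C)C(C)(C)C)/C=C(\C)CO[Si](C)(C)C(C)(C)C)[C@@H](C)C12OC(c3ccccc3)C(c3ccccc3)O2 | intermediate
27 | (4R,5R,6R)-5-[(2E,6E,9S,10E)-9,12-bis[(tert-butyldimethylsilyl)oxy]-3,7,11-trimethyldodeca-2,6,10-trienyl]-4-hydroxy-2,3-dimethoxy-6-methylcyclohex-2-en-1-one | COC1=C(OC)[C@H](O)[C@H](C/C=C(\C)CC/C=C(\C)C[C@H](O[Si](C)(C)C(C)(C)C)/C=C(\C)CO[Si](C)(C)C(C)(C)C)[C@@H](C)C1=O | intermediate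
28 | (4R,5R,6R)-4-hydroxy-5-[(2E,6E,9S,10E)-9,12-dihydroxy-3,7,11-trimethyldodeca-2,6,10-trienyl]-2,3-dimethoxy-6-methylcyclohex-2-en-1-one | COC1=C(OC)[C@H](O)[C@H](C/C=C(\C)CC/C=C(\C)C[C@H](O)/C=C(\C)CO)[C@@H](C)C1=O | target

Total step count: 15. Longest linear sequence: 13 steps (steps 1–9 and 12–15).

Steps most likely to fail

Step 12. The facial discrimination of the 6π closure by the diphenyldioxolane may be too weak, or the ring opening may be slow because one ketal oxygen has to turn inward. The fallback sets out from 15 and returns at 27, using known chemistry without ring expansion. Commercial 2,3,4-trimethoxyphenol would be oxidised with PhI(OAc)2 in methanol to 2,3,4,4-tetramethoxycyclohexa-2,5-dien-1-one F1. Copper-catalysed asymmetric conjugate addition of dimethylzinc (Cu(OTf)2, chiral phosphoramidite of the enantiomer that gives the R methyl centre), with trapping by TMSOTf, should give the trimethylsilyl enol ether of (5R)-2,3,4,4-tetramethoxy-5-methylcyclohex-2-en-1-one F2. Methyllithium would regenerate the lithium enolate, which is alkylated by 15 anti to the methyl group to the trans dimethyl-ketal ketone F3. L-Selectride should give the cis dimethyl-ketal alcohol F4, and mild aqueous acid hydrolyses the dimethyl ketal to 27.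

Step 14. Acid ionisation of the allylic C4 hydroxyl may compete with ketal hydrolysis and lead to dehydration and aromatisation. The fallback sets out from 26 and returns at 27. Acetylation (Ac2O, DMAP, pyridine) would give the C4 acetate of 26 F5, in which ionisation at C4 is suppressed. The same acid hydrolysis then gives the C4 acetate of 27 F6, and K2CO3 in methanol at 0 °C removes the acetate to give 27.

Step 4. The α-aminoxy aldehyde may racemise before olefination, so that C9′ is obtained with insufficient enantiomeric purity. The fallback sets out from 10 and returns at 10 with the centre set by a reagent instead of the enamine step. Oxidation of 10 with Dess–Martin periodinane would give the 4-oxo enoate F7, and Corey–Bakshi–Shibata reduction with the (R)-methyl oxazaborolidine and catecholborane (alkenyl as the large group) should return 10 as the 4S alcohol.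

Further compounds
F1 | step 12 | 2,3,4,4-tetramethoxycyclohexa-2,5-dien-1-one | COC1=C(OC)C(OC)(OC)C=CC1=O
F2 | step 12 | trimethylsilyl enol ether of (5R)-2,3,4,4-tetramethoxy-5-methylcyclohex-2-en-1-one | COC1=C(OC)C(O[Si](C)(C)C)=C[C@@H](C)C1(OC)OC
F3 | step 12 | (5R,6R)-6-[(2E,6E,9S,10E)-9,12-bis[(tert-butyldimethylsilyl)oxy]-3,7,11-trimethyldodeca-2,6,10-trienyl]-2,3,4,4-tetramethoxy-5-methylcyclohex-2-en-1-one | COC1=C(OC)C(=O)[C@H](C/C=C(\C)CC/C=C(\C)C[C@H](O[Si](C)(C)C(C)(C)C)/C=C(\C)CO[Si](C)(C)C(C)(C)C)[C@@H](C)C1(OC)OC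
F4 | step 12 | (1R,5R,6R)-6-[(2E,6E,9S,10E)-9,12-bis[(tert-butyldimethylsilyl)oxy]-3,7,11-trimethyldodeca-2,6,10-trienyl]-2,3,4,4-tetramethoxy-5-methylcyclohex-2-en-1-ol | COC1=C(OC)[C@H](O)[C@H](C/C=C(\C)CC/C=C(\C)C[C@H](O[Si](C)(C)C(C)(C)C)/C=C(\C)CO[Si](C)(C)C(C)(C)C)[C@@H](C)C1(OC)OC
F5 | step 14 | C4 acetate of 26 | COC1=C(OC)[C@H](OC(C)=O)[C@H](C/C=C(\C)CC/C=C(\C)C[C@H](O[Si](C)(C)C(C)(C)C)/C=C(\C)CO[Si](C)(C)C(C)(C)C)[C@@H](C)C12OC(c3ccccc3)C(c3ccccc3)O2
F6 | step 14 | C4 acetate of 27 | COC1=C(OC)[C@H](OC(C)=O)[C@H](C/C=C(\C)CC/C=C(\C)C[C@H](O[Si](C)(C)C(C)(C)C)/C=C(\C)CO[Si](C)(C)C(C)(C)C)[C@@H](C)C1=O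
F7 | step 4 | ethyl (2E,6E,10E)-12-[(4-methoxybenzyl)oxy]-2,6,10-trimethyl-4-oxododeca-2,6,10-trienoate | COc1ccc(COC/C=C(\C)CC/C=C(\C)CC(=O)/C=C(\C)C(=O)OCC)cc1
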